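Compare two drains on the substrate by hand before you start any fit: turnover into target and dimerisation into homo dimer.

| flask | substrate | partner | free catalyst | remark | time |
|---|---|---|---|---|---|
| green | 0.076 M | 0.027 M | 7.6 mM | run made earlier |  |
| violet | 0.076 M | 0.055 M | 7.6 mM | run made earlier |  |
| amber | 0.076 M | 0.089 M | 7.6 mM | run made earlier |  |
| blue | 0.076 M | 0.0988 M | 7.5 mM | run made earlier |  |
| elm | 0.15 M | 0.0250 M | 30 mM |  | 10 h |
| cedar | 0.076 M | 0.0988 M | 2.0 mM |  | 10 h |
| larch | 0.020 M | 0.0988 M | 7.6 mM |  | 10 h |
| birch | 0.076 M | 0.0988 M | 7.6 mM |  | 10 h |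

| run | time / h | target / % | substrate / % |
|---|---|---|---|
| green | 0.417 | 2.3 | 85.0 |
| green | 1.33 | 11.0 | 72.3 |
| green | 2.50 | 22.1 | 55.7 |
| green | 4.00 | 33.0 | 42.5 |
| green | 5.00 | 34.0 | 38.5 |
| violet | 0.417 | 2.3 | 85.4 |
| violet | 0.833 | 5.5 | 78.5 |
| violet | 1.33 | 11.1 | 71.9 |
| violet | 2.50 | 22.1 | 56.2 |
| violet | 5.00 | 45.7 | 29.2 |
| amber | 0.417 | 2.1 | 85.2 |
| amber | 1.33 | 11.4 | 72.3 |
| amber | 2.50 | 22.4 | 55.8 |
| amber | 4.00 | 37.3 | 39.1 |
| amber | 5.00 | 45.9 | 29.2 |
| blue | 0.417 | 2.9 | 85.1 |
| blue | 1.33 | 11.3 | 71.5 |
| blue | 2.50 | 22.6 | 57.4 |
| blue | 4.00 | 36.4 | 39.9 |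
| blue | 5.00 | 45.4 | 29.5 |

(each reading ± 0.5 percentage points)

- a species is counted by the substrate in it: one homo dimer counts as two
- on the list of suspects stand: substrate + free catalyst -> catalyst intermediate A; catalyst intermediate A -> catalyst intermediate B; partner + catalyst intermediate B -> catalyst intermediate C; catalyst intermediate C -> free catalyst + target; 2 substrate -> homo dimer

- all flasks from highest to lowest amount of target, in percent of the substrate charged, at 10 h (elm / cedar / larch / birch)
- the same order at 30 min (elm / cedar / larch / birch)
- the amount of target, in percent of the substrate charged of the flask you put first, at 10 h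
- the amount of target, in percent of the substrate charged of the flask you put last, at 10 h

Up to 2.50 h, the target readings of the green, violet, amber and blue runs agree within the scatter, although their partner differs. Between 1.33 h and 5.00 h, the blue run gives a turnover frequency of 0.942 h⁻¹ on the charged catalyst. Multiplied by the charged [free catalyst]/[substrate], this gives my estimate of the fraction of charge turned per hour: 0.358 h⁻¹ in larch, 0.188 h⁻¹ in elm, 0.0942 h⁻¹ in birch and 0.0248 h⁻¹ in cedar. So I expect larch to lead elm, elm to lead birch and birch to lead cedar at 30 min.

Now the second drain. At 5.00 h, the blue balance of substrate and target misses 25 percentage points, and bound catalyst can hold 9.87% of the charge, so the blue readings put homo dimer near 15.2% or above. The drain ratio, homo dimer made per target made, is then 0.335. While partner lasts and turnover keeps that frequency, I take it to scale as [substrate]²/[free catalyst] on the charges. I also expect it to drift down during a run, since in my reckoning the dimer drain falls with [substrate]² while turnover holds its line, so I take 1/(1+ratio) as a rough floor on the target share of a flask that consumes its substrate.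

For larch the ratio is 0.0229, a floor of 97.8%. Birch has a floor of 75.1%, under a turnover budget, turnover frequency times catalyst charge times time over substrate charge, of 94.2%, and larch's floor stands above that budget. Cedar's budget is 24.8%, below birch's floor. Green reads 34.0% target at 5.00 h, close to its partner charge of 35.5% of the substrate, so I cap elm's target at its partner, the limiting reagent, which is 16.7% of the substrate, below cedar's budget.

The forecast agrees on the order: larch > birch > cedar > elm at 10 h, larch > elm > birch > cedar at 30 min, with 98% first and 16.6% last. Of the early order it says, “Larch over elm is the uncertain call.”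

The flasks stand at larch > birch > cedar > elm and larch > elm > birch > cedar, with 98.6% first and 16.7% last.

    substrate + free catalyst → catalyst intermediate A (k = 5.20 M⁻¹ min⁻¹)
    catalyst intermediate A → catalyst intermediate B (k = 0.0740 min⁻¹)
    partner + catalyst intermediate B → catalyst intermediate C (k = 36.0 M⁻¹ min⁻¹)
    catalyst intermediate C → free catalyst + target (k = 0.0230 min⁻¹)
    2 substrate → homo dimer (k = 0.00960 M⁻¹ min⁻¹)

At 10 h, larch holds 1.35% homo dimer beside 98.6% target, a ratio of 0.0137, less than the reckoned 0.0229. Now charge larch's neighbour with 0.080 M substrate: the ratio becomes 0.367, a floor of 73.2%, and the budget is 89.4%. At 10 h, that flask gives 78.7% target, with 18.2% homo dimer.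

Readings and results stem from a simulated flask with constants of no real substance.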